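**Retrosynthetic overview**

1. The succinimide ring is closed last. C12–C13 comes from an Evans syn-aldol of a C12 aldehyde with a 3-cyanopropanoyl oxazolidinone, followed by nitrile hydration and imide closure that releases the auxiliary.
2. The ring B array (7β-OAc, C8=C17, 9β-CH2) is unmasked from a silylmethyl donor–acceptor cyclopropane (C8–C9–C11) by desilylative cleavage of C8–C11.
3. The key disconnection is C9–C11. An acyl carbene hung on O7 (O7–C12(=O)–C11H) adds intramolecularly [2+1] to the C8=C9 allylsilane, closing a temporary cyclopropane and a temporary γ-lactone.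
4. Enabling feature: in ring B, C7 (bearing O7), the sp2 carbon C8 and C9 are contiguous, and O7 and C11 lie on the same β face, cis-1,3 across C8. The easily set C7 carbinol can therefore relay its configuration to C9 against the steric bias of the angular C10 methyl.
5. Rings A and B come with (S)-octalone (gem-dimethylation, deoxygenation, allylic oxidation, reduction), and C2–Cl comes from site-selective C–H chlorination. Ring order: A/B (given), then cyclopropane plus lactone (temporary), then succinimide.

Key step: step 11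

Remark: labdane numbering is used throughout (C1–C10 decalin, C17 on C8, C18/C19 on C4, C20 on C10, C11–C16 side chain). β is the face of C20. The (S)-octalone 1 is assumed to be a catalogue compound.

**Step 1**
Reactants: 1 (S)-octalone: (S)-4a-methyl-4,4a,5,6,7,8-hexahydronaphthalen-2(3H)-one
Product: 2 β,γ-enone: 4,4,10β-trimethyl-Δ5-octal-3-one
Conditions: KOtBu (3 equiv), MeI (4 equiv), tBuOH, 25 °C
Reagents that add atoms: iodomethane, CI
Why: Deconjugative double α-alkylation of the extended enolate puts both methyl groups on C4 and locks the alkene at C5=C6, with no stereocenter made and C10 untouched.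

**Step 2**
Reactants: 2 β,γ-enone
Product: 4 olefin: 4,4,10β-trimethyl-Δ5-octalin, via hydrazone 3 (not isolated)
Conditions: N2H4·H2O, KOH, diethylene glycol, 130 → 200 °C
Reagents that add atoms: none
Why: Wolff–Kishner reduction (Huang-Minlon variant) removes the C3 carbonyl, and the alkene cannot migrate into conjugation because C4 and C10 are quaternary.

**Step 3**
Reactants: 4 olefin
Product: 5 enone: 4,4,10β-trimethyl-Δ5-octal-7-one
Conditions: Rh2(cap)4 (cap = caprolactamate, 0.5 mol %), tBuOOH (aq), K2CO3, CH2Cl2, 25 °C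
Reagents that add atoms: tert-butyl hydroperoxide, CC(C)(C)OO
Why: Peroxyl-radical allylic oxidation, well known for Δ5-steroids, can only strike C7 because the other allylic carbons C4 and C10 are quaternary.

**Step 4**
Reactants: 5 enone
Product: 6 trans-decalone: 4,4,10β-trimethyl-5αH-decal-7-one
Conditions: Li (2.5 equiv), NH3(l)/THF, tBuOH (1 equiv), −78 °C; NH4Cl
Reagents that add atoms: none
Why: In this dissolving-metal enone reduction the β-carbanion at C5 is protonated axially from the α face, which sets 5α-H and the trans ring fusion as with 4-en-3-one steroids.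

**Step 5**
Reactants: 6 trans-decalone
Product: 7 chloro ketone: 2α-chloro-4,4,10β-trimethyl-5αH-decal-7-one
Conditions: ArC(O)N(Cl)tBu [Ar = 3,5-(CF3)2C6H3] (1 equiv), Cs2CO3, PhH, visible light, 55 °C
Reagents that add atoms: N-tert-butyl-N-chloro-3,5-bis(trifluoromethyl)benzamide, CC(C)(C)N(Cl)C(=O)c1cc(cc(c1)C(F)(F)F)C(F)(F)F
Why: In this site-selective radical C–H chlorination (amidyl hydrogen abstraction, chlorine-atom transfer chain) the ketone deactivates ring B, C1 and C3 are shielded by C20 and the gem-dimethyl group, and the C2 radical takes chlorine from the α face opposite the two axial methyls, giving the equatorial 2α-chloride as known for drimane-type decalins with the same ring A.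

**Step 6**
Reactants: 7 chloro ketone
Product: 8 chloro enone: 2α-chloro-4,4,10β-trimethyl-5αH-Δ8(9)-octal-7-one
Conditions: IBX (1.3 equiv), DMSO/PhMe, 70 °C
Reagents that add atoms: none
Why: IBX dehydrogenation follows the enol, and trans-fused decal-7-ones enolize toward C8 just as 5α-3-keto steroids enolize toward C2, so the C8=C9 enone should form without touching a stereocenter.

**Step 7**
Reactants: 8 chloro enone
Product: 9 iodo enone: 8-iodo derivative of 8
Conditions: I2 (1.5 equiv), pyridine/CH2Cl2, 0 → 25 °C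
Reagents that add atoms: iodine, II
Why: Baylis–Hillman-type α-iodination (pyridine adds to C9, the enolate is iodinated at C8, pyridine leaves) is known for 4,4-disubstituted cyclohexenones.

**Step 8**
Reactants: 9 iodo enone
Product: 10 silylmethyl enone: 8-(trimethylsilylmethyl) derivative of 8
Conditions: Me3SiCH2MgCl, ZnCl2, THF, 0 °C; then 9, Pd(PPh3)4 (5 mol %), 25–50 °C
Reagents that add atoms: (trimethylsilyl)methylmagnesium chloride, C[Si](C)(C)C[Mg]Cl
Why: Negishi coupling of an α-iodoenone with an alkylzinc lacking β-hydrogen places C17 with its silyl group on C8, while the ketone and the alkyl chloride are inert to the zinc reagent.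

**Step 9**
Reactants: 10 silylmethyl enone
Product: 11 allylic alcohol: 2α-chloro-7β-hydroxy-8-(trimethylsilylmethyl)-4,4,10β-trimethyl-5αH-Δ8(9)-octalin
Conditions: NaBH4, CeCl3·7H2O, MeOH, −78 → 0 °C
Reagents that add atoms: none
Why: In the Luche 1,2-reduction hydride attacks C7 axially from the α face, so the pseudo-equatorial 7β-alcohol should result as with 1-en-3-one steroids.

**Step 10**
Reactants: 11 allylic alcohol
Product: 13 diazoacetate of 11 at O7, via bromoacetate 12 (not isolated)
Conditions: BrCH2COBr, NaHCO3, MeCN, 0 °C; then TsNHNHTs, DBU, THF, 0 °C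
Reagents that add atoms: bromoacetyl bromide, BrCC(Br)=O; N,N'-ditosylhydrazine, Cc1ccc(cc1)S(=O)(=O)NNS(=O)(=O)c1ccc(C)cc1
Why: O-acylation, N-alkylation of the ditosylhydrazine and twofold base-induced loss of sulfinate (Bamford–Stevens-type) install the diazoacetate tether without touching C7.

**Step 11**
Reactants: 13 diazoacetate
Product: 15 cyclopropane lactone (C11 bridges C8 and C9 on the β face; γ-lactone O7–C12(=O)–C11 cis-fused at C7–C8; CH2SiMe3 on C8), via rhodium carbene 14 (not isolated)
Conditions: Rh2(cap)4 (1 mol %), CH2Cl2, reflux, slow addition of 13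
Reagents that add atoms: none
Why: Rh2(cap)4 takes N2 out of 13, and the electrophilic metal carbene 14 adds to the electron-rich C8=C9 allylsilane in an asynchronous concerted [2+1] step in which C9–C11 runs ahead while positive charge builds at C8, which is tertiary and β to silicon. The closest known reaction type is the intramolecular cyclopropanation of cyclohex-2-enyl and other secondary allylic diazoacetates with dirhodium carboxamidates or copper salicylaldimines to 3-oxabicyclo[3.1.0]hexan-2-ones. Two rings close at once: the three-membered ring C8–C9–C11 by the [2+1] addition, and the five-membered lactone O7–C12–C11–C8–C7 by the C8–C11 bond (an exo closure onto C8), cis-fused to ring B along C7–C8. C8 and C9 are set by the three-atom tether, which lets C11 reach the alkene only from the β face that carries O7, so C11 is forced syn to the angular C10 methyl against the intrinsic α preference of ring B; C11 is set because C12 must remain in the lactone, cis to C7. The step needs chemoselectivity for the alkene over insertion into C6–H, over carbene dimers and over the C–Cl bond, which the nucleophilic allylsilane, the mild carboxamidate ligands and slow addition should secure. Premature desilylative collapse is held back because it would give a strained lactone bridge across C7 and C9.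

**Step 12**
Reactants: 15 cyclopropane lactone
Product: 17 acetoxy Weinreb amide (7β-OAc; cyclopropane C8–C9–C11 intact; C12 as N-methoxy-N-methylamide), via chloromagnesium alkoxide 16 (not isolated)
Conditions: MeNH(OMe)·HCl, iPrMgCl, THF, −20 → 0 °C; then Ac2O, DMAP, 0 → 25 °C
Reagents that add atoms: N,O-dimethylhydroxylamine hydrochloride, CNOC.Cl; acetic anhydride, CC(=O)OC(C)=O
Why: Weinreb aminolysis of the lactone frees O7 as its alkoxide, which is acetylated in the same flask so that relactonization is blocked and the final 7β-acetate is in place with no stereocenter touched.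

**Step 13**
Reactants: 17 acetoxy Weinreb amide
Product: 18 acetoxy cyclopropanecarbaldehyde (C12 as CHO)
Conditions: Cp2Zr(H)Cl (1.5 equiv), THF, 25 °C; H2O work-up
Reagents that add atoms: none
Why: Schwartz reduction of tertiary amides stops at the aldehyde level and leaves esters alone, and at this stage no alkene is present that could be hydrozirconated.

**Step 14**
Reactants: 18 acetoxy cyclopropanecarbaldehyde
Product: 20 enal precursor: 7β-acetoxy-2α-chloro-13,14,15,16-tetranorlabd-8(17)-en-12-al, via silyl enol ether 19 (not isolated)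
Conditions: TMSOTf (10 mol %), CH2Cl2, −78 °C; then aq. citric acid, THF, 0 °C
Reagents that add atoms: none
Why: Proposed new method: O-silylation of the aldehyde by TMSOTf makes C12 a strong acceptor, the C8–C11 bond of the donor–acceptor cyclopropane ionizes toward C8 (tertiary and β-silicon-stabilized, unlike secondary neopentyl C9), and loss of the silyl group from C17 regenerates TMSOTf and leaves the C8=C17 methylene plus the C11=C12 silyl enol ether, which masks the aldehyde from Prins-type closure until hydrolysis; C9 is not involved and keeps its configuration; the closest known reaction types are the Lewis-acid-promoted silicon-assisted ring opening of silylmethyl donor–acceptor cyclopropanes, the electrophilic opening of cyclopropylmethylsilanes, and the fluoride-induced opening of 2-siloxycyclopropanecarboxylates.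

**Step 15**
Reactants: 21 (R)-4-benzyl-2-oxazolidinone; 22 3-cyanopropanoic acid
Product: 24 (R)-4-benzyl-3-(3-cyanopropanoyl)oxazolidin-2-one, via mixed anhydride 23 (not isolated)
Conditions: 22, PivCl, Et3N, THF, −20 °C; then 21, LiCl, −20 → 25 °C
Reagents that add atoms: none
Why: Mixed-anhydride N-acylation of an oxazolidinone with LiCl activation is standard and leaves the auxiliary stereocenter untouched.

**Step 16**
Reactants: 20 aldehyde; 24 cyanopropanoyl oxazolidinone
Product: 27 syn-aldol adduct (12S,13R; C14–C15 as CH2CN; C16 on the auxiliary), via boron enolate 25 (not isolated), via boron aldolate 26 (not isolated)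
Conditions: 24, Bu2BOTf, Et3N, CH2Cl2, −78 → 0 °C; 20, −78 → 0 °C; pH 7 buffer, MeOH, H2O2, 0 °C
Reagents that add atoms: none
Why: In the Evans syn-aldol the Z-boron enolate reacts through a Zimmerman–Traxler chair whose open face is fixed by the (R)-benzyl group, which sets 12S and 13R independently of the remote decalin.

**Step 17**
Reactants: 27 syn-aldol adduct
Product: 29 haterumaimide N, via primary amide 28 (not isolated)
Conditions: [PtH{(PMe2O)2H}(PMe2OH)] (5 mol %), EtOH/H2O, 70 °C; then DBU (0.2 equiv), CH2Cl2, 0 °C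
Reagents that add atoms: water, O
Why: Neutral platinum-catalysed nitrile hydration gives the primary amide, whose nitrogen attacks the activated N-acyl carbonyl C16 in a 5-exo-trig acyl transfer that closes the succinimide and expels the auxiliary, with no strong base present to disturb C12, C13 or the acetate.

**Compound list**

1 | (S)-4a-methyl-4,4a,5,6,7,8-hexahydronaphthalen-2(3H)-one | C1CCC2=CC(=O)CC[C@]2(C)C1 | starting material
2 | 4,4,10β-trimethyl-Δ5-octal-3-one | C1CC=C2C(C)(C)C(=O)CC[C@]2(C)C1 | intermediate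
3 | hydrazone of 2 | C1CC=C2C(C)(C)C(=NN)CC[C@]2(C)C1 | intermediate
4 | 4,4,10β-trimethyl-Δ5-octalin | C1CC=C2C(C)(C)CCC[C@]2(C)C1 | intermediate
5 | 4,4,10β-trimethyl-Δ5-octal-7-one | O=C1C=C2C(C)(C)CCC[C@]2(C)CC1 | intermediate
6 | 4,4,10β-trimethyl-5αH-decal-7-one | O=C1C[C@H]2C(C)(C)CCC[C@]2(C)CC1 | intermediate
7 | 2α-chloro-4,4,10β-trimethyl-5αH-decal-7-one | O=C1C[C@H]2C(C)(C)C[C@H](Cl)C[C@]2(C)CC1 | intermediate
8 | 2α-chloro-4,4,10β-trimethyl-5αH-Δ8(9)-octal-7-one | O=C1C[C@H]2C(C)(C)C[C@H](Cl)C[C@]2(C)C=C1 | intermediate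
9 | 8-iodo enone | O=C1C[C@H]2C(C)(C)C[C@H](Cl)C[C@]2(C)C=C1I | intermediate
10 | 8-(trimethylsilylmethyl) enone | O=C1C[C@H]2C(C)(C)C[C@H](Cl)C[C@]2(C)C=C1C[Si](C)(C)C | intermediate
11 | 7β-allylic alcohol | O[C@H]1C[C@H]2C(C)(C)C[C@H](Cl)C[C@]2(C)C=C1C[Si](C)(C)C | intermediate
12 | 7β-bromoacetate | BrCC(=O)O[C@H]1C[C@H]2C(C)(C)C[C@H](Cl)C[C@]2(C)C=C1C[Si](C)(C)C | intermediate
13 | 7β-diazoacetate | [N-]=[N+]=CC(=O)O[C@H]1C[C@H]2C(C)(C)C[C@H](Cl)C[C@]2(C)C=C1C[Si](C)(C)C | intermediate
14 | rhodium carbene (ligands and second rhodium not drawn) | [Rh]=CC(=O)O[C@H]1C[C@H]2C(C)(C)C[C@H](Cl)C[C@]2(C)C=C1C[Si](C)(C)C | intermediate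
15 | cyclopropane lactone (C11 β-bridging C8/C9, lactone O7–C12–C11) | C[Si](C)(C)C[C@@]12[C@H]3OC(=O)[C@@H]1[C@@H]2[C@@]4(C)C[C@@H](Cl)CC(C)(C)[C@@H]4C3 | intermediate
16 | chloromagnesium 7β-alkoxide of the cyclopropyl Weinreb amide | C[Si](C)(C)C[C@]12[C@@H](O[Mg]Cl)C[C@H]3C(C)(C)C[C@H](Cl)C[C@]3(C)[C@H]1[C@H]2C(=O)N(C)OC | intermediate
17 | 7β-acetoxy cyclopropyl Weinreb amide | C[Si](C)(C)C[C@]12[C@@H](OC(C)=O)C[C@H]3C(C)(C)C[C@H](Cl)C[C@]3(C)[C@H]1[C@H]2C(=O)N(C)OC | intermediate
18 | 7β-acetoxy cyclopropanecarbaldehyde | C[Si](C)(C)C[C@]12[C@@H](OC(C)=O)C[C@H]3C(C)(C)C[C@H](Cl)C[C@]3(C)[C@H]1[C@H]2C=O | intermediate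
19 | C11=C12 trimethylsilyl enol ether (mixture of enol ether geometries, no alkene descriptor drawn) | C=C1[C@@H](OC(C)=O)C[C@H]2C(C)(C)C[C@H](Cl)C[C@]2(C)[C@H]1C=CO[Si](C)(C)C | intermediate
20 | 7β-acetoxy-2α-chloro-13,14,15,16-tetranorlabd-8(17)-en-12-al | C=C1[C@@H](OC(C)=O)C[C@H]2C(C)(C)C[C@H](Cl)C[C@]2(C)[C@H]1CC=O | intermediate
21 | (R)-4-benzyl-2-oxazolidinone | O=C1OC[C@@H](Cc2ccccc2)N1 | starting material
22 | 3-cyanopropanoic acid | N#CCCC(=O)O | starting material
23 | 3-cyanopropanoic pivalic anhydride | N#CCCC(=O)OC(=O)C(C)(C)C | intermediate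
24 | (R)-4-benzyl-3-(3-cyanopropanoyl)oxazolidin-2-one | N#CCCC(=O)N1[C@H](Cc2ccccc2)COC1=O | intermediate
25 | Z-dibutylboron enolate of 24 | CCCCB(CCCC)O/C(=C\CC#N)N1[C@H](Cc2ccccc2)COC1=O | intermediate
26 | dibutylboron aldolate | C=C1[C@@H](OC(C)=O)C[C@H]2C(C)(C)C[C@H](Cl)C[C@]2(C)[C@H]1C[C@H](OB(CCCC)CCCC)[C@@H](CC#N)C(=O)N1[C@H](Cc2ccccc2)COC1=O | intermediate
27 | syn-aldol adduct (12S,13R) | C=C1[C@@H](OC(C)=O)C[C@H]2C(C)(C)C[C@H](Cl)C[C@]2(C)[C@H]1C[C@H](O)[C@@H](CC#N)C(=O)N1[C@H](Cc2ccccc2)COC1=O | intermediate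
28 | primary amide from 27 | C=C1[C@@H](OC(C)=O)C[C@H]2C(C)(C)C[C@H](Cl)C[C@]2(C)[C@H]1C[C@H](O)[C@@H](CC(N)=O)C(=O)N1[C@H](Cc2ccccc2)COC1=O | intermediate
29 | haterumaimide N | C=C1[C@@H](OC(C)=O)C[C@H]2C(C)(C)C[C@H](Cl)C[C@]2(C)[C@H]1C[C@H](O)[C@H]1CC(=O)NC1=O | target

**Step count**

Total step count: 17.
Longest linear sequence: 16 (steps 1–14, 16, 17).

**Steps most likely to fail**

**Step 14 (labelled step).**
- What may go wrong: the Lewis acid ionizes the cyclopropylcarbinyl C7–OAc bond, or the ring opens without loss of silicon, so that skeletal rearrangement overtakes the clean C8–C11 cleavage.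
- Fallback (known chemistry only, from 11 back to 20, without any cyclopropane): Eschenmoser–Claisen rearrangement of 11 (MeC(OMe)2NMe2, xylene, 140 °C) passes the 7β C–O bond suprafacially into the 9β C9–C11 bond and should give the Δ7 allylsilane dimethylamide F1. mCPBA (NaHCO3, CH2Cl2, 0 °C) epoxidizes the allylsilane from the open α face to the 7α,8α-epoxysilane F2. AcOH in MeOH opens it with Peterson-type loss of silicon to the 7α-hydroxy-8(17)-ene amide F3. Mitsunobu inversion with AcOH (PPh3, DIAD, THF) gives the 7β-acetoxy amide F4, and Cp2Zr(H)Cl reduces the amide to 20.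

**Step 11.**
- What may go wrong: carbene dimerization, insertion into the C6–H bond, or too slow an approach to the β face under the C10 methyl.
- Fallback (from 11 back to 20): hydroxyl-directed Simmons–Smith cyclopropanation (Et2Zn, CH2I2, CH2Cl2, 0 °C) delivers CH2 as C11 to the β face syn to the 7β-OH and should give the cyclopropyl carbinol F5. Ac2O in pyridine gives the cyclopropyl acetate F6. Formylative ring opening of the cyclopropylmethylsilane (Cl2CHOMe, TiCl4, CH2Cl2, −78 °C; then water) gives 20: the electrophile attacks the unhindered C11, C8–C11 breaks and silicon leaves.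

**Step 17.**
- What may go wrong: the free C12 hydroxyl attacks the newly formed amide (γ-lactone formation), or the base triggers retro-aldol cleavage or loss of the acetate before the imide closes.
- Fallback (from 27 back to 29, with the hydroxyl masked): TESOTf and 2,6-lutidine give the triethylsilyl ether F7. The same platinum hydration gives the silylated primary amide F8. Cs2CO3 in MeCN closes the silylated imide F9 with release of the auxiliary, and HF·pyridine in THF frees 29.

**Further compounds**

F1 | step 14 | Δ7 allylsilane 9β-acetic acid dimethylamide | C[Si](C)(C)CC1=CC[C@H]2C(C)(C)C[C@H](Cl)C[C@]2(C)[C@H]1CC(=O)N(C)C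
F2 | step 14 | 7α,8α-epoxysilane dimethylamide | C[Si](C)(C)C[C@@]12O[C@@H]1C[C@H]3C(C)(C)C[C@H](Cl)C[C@]3(C)[C@H]2CC(=O)N(C)C
F3 | step 14 | 7α-hydroxy-8(17)-ene dimethylamide | C=C1[C@H](O)C[C@H]2C(C)(C)C[C@H](Cl)C[C@]2(C)[C@H]1CC(=O)N(C)C
F4 | step 14 | 7β-acetoxy-8(17)-ene dimethylamide | C=C1[C@@H](OC(C)=O)C[C@H]2C(C)(C)C[C@H](Cl)C[C@]2(C)[C@H]1CC(=O)N(C)C
F5 | step 11 | 8β,9β-methano 7β-carbinol (C11 as CH2) | C[Si](C)(C)C[C@]12[C@@H](O)C[C@H]3C(C)(C)C[C@H](Cl)C[C@]3(C)[C@H]1C2
F6 | step 11 | 8β,9β-methano 7β-acetate | C[Si](C)(C)C[C@]12[C@@H](OC(C)=O)C[C@H]3C(C)(C)C[C@H](Cl)C[C@]3(C)[C@H]1C2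
F7 | step 17 | 12-O-triethylsilyl aldol adduct | C=C1[C@@H](OC(C)=O)C[C@H]2C(C)(C)C[C@H](Cl)C[C@]2(C)[C@H]1C[C@H](O[Si](CC)(CC)CC)[C@@H](CC#N)C(=O)N1[C@H](Cc2ccccc2)COC1=O
F8 | step 17 | 12-O-triethylsilyl primary amide | C=C1[C@@H](OC(C)=O)C[C@H]2C(C)(C)C[C@H](Cl)C[C@]2(C)[C@H]1C[C@H](O[Si](CC)(CC)CC)[C@@H](CC(N)=O)C(=O)N1[C@H](Cc2ccccc2)COC1=O
F9 | step 17 | 12-O-triethylsilyl haterumaimide N | C=C1[C@@H](OC(C)=O)C[C@H]2C(C)(C)C[C@H](Cl)C[C@]2(C)[C@H]1C[C@H](O[Si](CC)(CC)CC)[C@H]1CC(=O)NC1=O
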